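(The data are simulated for an exercise; noise was put on by code.)

In the oak run the substrate comes to rest near 66.5 %, higher than the 55.0 % its charge of coupling partner could pay for, so some partner seems to leave by a second exit.

| flask | substrate | coupling partner | remark | time |
|---|---|---|---|---|
| oak | 0.10 M | 0.045 M | run made earlier |  |
| elm | 0.10 M | 0.18 M | run made earlier |  |
| ash | 0.15 M | 0.090 M | run made earlier |  |
| flask | 0.10 M | 0.0900 M |  | 10 min |

| run | time / min | substrate / % | mono adduct / % | bis adduct / % |
|---|---|---|---|---|
| oak | 2.50 | 71.9 | 28.6 | 0.1 |
| oak | 5.00 | 67.4 | 30.6 | 0.9 |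
| oak | 8.00 | 66.9 | 32.5 | 0.7 |
| oak | 10.0 | 67.1 | 29.6 | 1.0 |
| oak | 12.0 | 65.5 | 32.6 | 1.4 |
| elm | 1.00 | 37.6 | 58.5 | 1.6 |
| elm | 2.00 | 24.5 | 72.7 | 2.9 |
| elm | 3.00 | 16.7 | 74.5 | 2.7 |
| elm | 6.00 | 9.0 | 77.9 | 3.4 |
| elm | 12.0 | 5.8 | 78.4 | 3.6 |
| ash | 1.00 | 68.4 | 30.5 | 0 |
| ash | 3.00 | 56.3 | 42.5 | 0.8 |
| ash | 6.00 | 51.9 | 45.4 | 0.7 |
| ash | 8.00 | 55.1 | 45.1 | 1.0 |
| ash | 12.0 | 52.0 | 42.0 | 0 |

(each reading ± 1 percentage point)

- the substrate standing at 10 min, as a percentage of the substrate charged
- the mono adduct standing at 10 min, as a percentage of the substrate charged
- the bis adduct standing at 10 min, as a percentage of the substrate charged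
- the triple product standing at 10 min, as a percentage of the substrate charged



Treat the partner as a tank with two drains, one proportional to the substrate level and one fixed in its time constant. Partner not spent on substrate, divided by the logarithm of substrate charged over substrate left, then gives 0.0282 M from oak. Your doubt is whether that survives other charges, but the last readings of ash, averaging 53.0 %, give 0.0307 M. I carry the mean, 0.0295 M, as the break-even level, the substrate concentration at which the two drains run equal.

At any substrate level A, a share A/(A+w) of the partner reaches substrate, which at the flask's charge is 77.2 %, or 0.0695 M spent. The objection is that the level falls as this happens, so I take the mean level, 0.0652 M, whose share of 68.9 % spends 0.0620 M and leaves 38.0 % substrate. Has the flask had time? Elm's first minute gives a substrate time constant of 1.02 min at its partner charge, so the partner's lifetime at the final level is about 2.73 min, and 10 min is longer, at 3.66 lifetimes. I therefore commit to that substrate figure, with mono adduct some points under what the substrate loses.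

The forecast, holding that “the partner also decays in parallel”, gave 41 % substrate, above my figure, with 56 % mono adduct, 1.7 % bis adduct and 1.2 % triple product. The flask gives 39.3 %, 56.0 %, 0.0810 % and 0.0180 %.

    substrate + coupling partner → mono adduct (k = 0.131 /M/s)
    coupling partner + mono adduct → bis adduct (k = 0.00936 /M/s)
    coupling partner + bis adduct → triple product (k = 0.00900 /M/s)
    substrate → decomposition product (k = 2.42 × 10⁻⁵ /s)
    substrate + bis adduct → side product (k = 0.243 /M/s)
    coupling partner ⇌ dormant form (K = 13.0, k = 0.00524 /s)

In the flask, half of the coupling up to 10 min is done by 0.667 min and half of the passage into the dormant form by 0.723 min, so the partner's two paths ran side by side. At 10 min the flask's partner, the limiting reagent, has 1.3 % of its charge free against 39 % of the substrate, with 0.0288 M in the dormant form beside the 0.0280 M my reckoning had set aside. In the neighbour flask with 0.036 M partner, the same break-even level gives a first spend of 0.0278 M, a mean level of 0.0861 M and 73.2 % substrate left. That neighbour flask, computed, holds 72.9 % substrate and 25.5 % mono adduct.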